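## Structural features

The target is a germacrane-type sesquiterpenoid: a ten-membered carbocycle (C1–C10) fused across C6–C7 to an α,β-unsaturated γ-lactone (C7=C11, C12 carbonyl, ring oxygen on C6). The large ring holds one endocyclic alkene, the Z-trisubstituted C4=C5 (C15 methyl on C4), and one exocyclic methylene, C10=C14. C11 carries the acetoxymethyl carbon C13. There are three stereocentres: C1 (R, free allylic alcohol), C3 (S, allylic acetate) and C6 (R, lactone carbinol). C1 and C3 are 1,3-related through C2, and C3 and C6 sit cis on the two ends of the Z alkene, so no stereocentre has a stereocentre as direct neighbour. The fragile points are C6–H (allylic and also the γ-hydrogen of the butenolide, so base can epimerise it), the C13 acetate (an allylic leaving group on an acceptor alkene), and the ring itself, which is open to transannular reactions under acid. The real difficulty is to form a ten-membered ring that contains a Z-trisubstituted alkene flanked by two oxygenated carbons, and to set three remote stereocentres without a rigid relay. The key step exploits the fact that C1–C6, with a ketone oxygen at C6, the Z C4=C5 alkene with its methyl and the C3 oxygen, are a 4-oxygenated 3-methylcyclohex-2-enone. C7–C8 and C9–C10(C14) are then a vinyl and an isopropenyl group on C6 and C1, so the macrocycle is a p-menthane six-membered ring expanded by four atoms.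

## Logic of the disconnections

23 to 21: the C1–O bond is cut and the C10=C14 alkene is moved back to C1=C10. A 1-hydroxy-10(14)-ene is the ene-transposition product of a 1(10)-ene, so this removes the C1 stereocentre and the only free hydroxyl, and both acetates can then be installed without differentiation. The forward step demands that singlet oxygen reacts only at C1=C10, takes hydrogen from C14 and approaches the face that gives 1R; 22 is reduced in the same flask.

21 to 19 (through 20): the two acetyl C–O bonds are cut and replaced by silyl ethers. Acetates would not survive potassium hydride, amide base or borohydride and carbonate, whereas silyl ethers do, and one exchange serves C3 and C13 together. The demand is a desilylation mild enough to leave C6–H of the butenolide alone.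

19 to 9 and 13 (through 17 and 15): the cuts are C7=C11 (as an aldol C7–C11 bond plus water), the O–C12 lactone bond and the C6–H bond. The butenolide is the dehydrated lactone of the aldol adduct between the C7 enolate of a C6 ketone and an α-keto ester, which delivers C11, C12 and C13 in one piece at the right oxidation levels. The gain is three carbons and one ring, and C6 reverts to a ketone. The demands are α′ enolisation at C7, hydride delivery to the correct face of C6, and loss of water toward C7 and not toward C13.

13 to 10 (through 11): the ketone C=O is traced to a C=CH2 group and the Si–O bond is cut. 10 already has the three carbons and the oxygen pattern. The demand is ozonolysis of an electron-poor alkene and use of 13 without storage.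

9 to 6: the C8–C9 bond is cut and the C6–C1 bond (germacrane numbering) is re-formed, which is the retro [3,3] shift. The ten-membered ring collapses to a cyclohexene, the Z alkene becomes a ring alkene whose geometry is fixed, and C3 is carried as a ring stereocentre. The demands are a trans arrangement of vinyl and isopropenyl in 6, a free tertiary hydroxyl, and a C3 protecting group inert to potassium hydride.

6 to 4 and 5: the bond between the carbinol carbon and the vinyl group is cut. This leaves an enone and a commercial nucleophile. The demand is 1,2-addition anti to the neighbouring isopropenyl group without enolisation of the acidic α-hydrogen.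

4 to 1 (through 3 and 2): the enone C=O is traced to an allylic CH2, the Si–O bond is cut, and the carbinol C–H is traced to hydride addition. 1 already has the ring, the methyl group, the isopropenyl stereocentre in the required absolute sense and an oxygen at the future C3, so a cis-selective reduction sets C3. This replaces a longer hydrocarbon entry that would need a γ-oxygenation of uncertain facial outcome next to an epimerisable centre. The demand is a site-selective allylic oxidation of 3.

## Other disconnections considered

Alternative 1: The cuts are C1–C2 and O–C3. The open-chain aldoxime A2 would be oxidised with NaOCl to nitrile oxide A3, which adds across the terminal alkene of its Z-diene to give the isoxazoline-bridged macrocycle A1. N–O cleavage, C3 acetylation and C1 reduction would follow.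
- In favour: one step closes the carbocycle and places both oxygens of the C1/C3 pair. C6 and the C13 acetate are fixed before ring closure, which is better than the chosen plan's late C6 reduction. The end game is about as short as that of the chosen plan.
- Against: A3 is a conjugated nitrile oxide that dimerises readily. The ring closure pays the full entropic price of a ten-membered ring and gives a strained bridged system. C3 is set only by remote induction from C6, and C1 again by substrate control. N–O reduction must spare the butenolide and the allylic acetate.
- Comparison: the chosen ring expansion has no cyclisation entropy and takes C3 from the chiral pool. The two plans are equal in having two substrate-controlled centres. A2 needs an asymmetric synthesis of a butenolide Z-diene, so the total step count is probably no lower.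

Alternative 2: The cut is C5–C6. Zerovalent palladium (for example Pd(PPh3)4) would insert into the alkenyl carbon–iodine bond of the seco iodide A5, and the base-generated butenolide dienolate would be alkenylated at its γ-carbon to give A4.
- In favour: the route is convergent, and the Z geometry is fixed in the iodide, which is equal to the chosen plan on that point. C1 and C3 are set in an open chain by reagent control and C10=C14 is present from the start; this is better than the chosen plan's ene step.
- Against: γ- versus α-selectivity of the dienolate is uncertain, as is reductive elimination from a medium-ring palladacycle. C6 is created during ring closure with only remote control. C6–H of A4 is more acidic than any hydrogen of A5, so epimerisation under the basic conditions is likely. Three different protecting groups lengthen the end game, and the two silyl ethers at C1 and C13 must be told apart.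
- Comparison: the bond formation has precedent mainly for aryl partners and small rings, so it is mechanistically less secure than the oxy-Cope step, and the linear sequence to A5 is probably longer.

Alternative 3: The cuts are C6–C7 and O–C12. CrCl2 (divalent chromium) with catalytic NiCl2 would convert the alkenyl iodide of the seco iodo enoate enal A7 into a nucleophile that adds to the C6 aldehyde, and the resulting alkoxide would close the lactone on the cis ester to give A6.
- In favour: this type of macrocyclisation is well established and tolerates the C3 acetate, which is equal to or better than the chosen plan at C3. Ring and butenolide form in one step, which is better than the three-step annulation of the chosen plan. C1 is set before closure.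
- Against: the Z-enal of A7 isomerises easily. C6 arises by 1,4-induction across the alkene, which is no more secure than the chosen plan's reduction. The tetrasubstituted iodo enoate must be made with defined geometry. The silyl ethers at C1 and C13 must be differentiated at the end, and a large excess of chromium salt at high dilution is needed.
- Comparison: the mechanism is as well precedented as the oxy-Cope step, but the synthesis of A7 (two stereocentres, three defined alkenes) makes the route clearly longer.

Key step: step 5

Remark: the ten-membered compounds are numbered as germacranes (C6 carries the ketone or lactone oxygen, C7 is its α-carbon, C11–C13 are the lactone side carbons, C14 is on C10, C15 on C4); six-membered compounds keep their own ring numbering.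

Remark: C7 and C11 of 15, 16, 17 and 18 are expected as diastereomer mixtures and are left undefined, because both carbons become sp2 in 19.

Remark: the p-menthane ring is taken from (S)-(+)-carvone (1), which has the isopropenyl configuration of (R)-limonene and already carries the future C3 oxygen; the precursor of the key step is unchanged.

Step 1
Reactants: 1 (S)-(+)-carvone, (5S)-2-methyl-5-(prop-1-en-2-yl)cyclohex-2-en-1-one
Product: 2 (1S,5S)-2-methyl-5-(prop-1-en-2-yl)cyclohex-2-en-1-ol (cis-carveol)
Conditions: NaBH4, CeCl3·7H2O, MeOH, −78 to 0 °C
Reagents that add atoms: none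
Why: Luche 1,2-reduction of the enone; hydride should add axially to the half-chair with the isopropenyl group equatorial, which places the hydroxyl cis to isopropenyl and sets the future C3 as S.

Step 2
Reactants: 2 (1S,5S)-cis-carveol
Product: 3 tert-butyl(dimethyl){[(1S,5S)-2-methyl-5-(prop-1-en-2-yl)cyclohex-2-en-1-yl]oxy}silane
Conditions: TBSCl, imidazole, DMF, rt
Reagents that add atoms: tert-butyldimethylsilyl chloride, CC(C)(C)[Si](C)(C)Cl
Why: Standard silylation of a secondary allylic alcohol; the silyl ether tolerates the chromium oxidant, the organocerium reagent, potassium hydride and amide base used later.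

Step 3
Reactants: 3 cis-carveol tert-butyldimethylsilyl ether
Product: 4 (4S,6S)-4-[(tert-butyldimethylsilyl)oxy]-3-methyl-6-(prop-1-en-2-yl)cyclohex-2-en-1-one
Conditions: CrO3, 3,5-dimethylpyrazole, CH2Cl2, −20 °C
Reagents that add atoms: chromium trioxide, O=[Cr](=O)=O
Why: Allylic C–H oxidation by the CrO3–3,5-dimethylpyrazole complex; the ring methylene on the CH= terminus of the trisubstituted alkene is the position such reagents convert to an enone, while the isopropenyl group is less electron-rich and the silyloxy methine is shielded. No stereocentre is formed, and the isopropenyl carbon, now α to the ketone, stays in its favoured pseudo-equatorial cis relation to the silyloxy group.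

Step 4
Reactants: 4 (4S,6S)-4-silyloxy-3-methyl-6-isopropenylcyclohex-2-enone; 5 vinylmagnesium bromide
Product: 6 (1S,4S,6S)-4-[(tert-butyldimethylsilyl)oxy]-1-ethenyl-3-methyl-6-(prop-1-en-2-yl)cyclohex-2-en-1-ol
Conditions: CH2=CHMgBr, CeCl3, THF, −78 °C; aq NH4Cl
Reagents that add atoms: none
Why: 1,2-Addition of the weakly basic organocerium reagent formed from 5, so the acidic α-hydrogen of 4 is not removed and conjugate addition to the β,β-disubstituted enone is avoided. The alkenyl nucleophile should enter opposite the adjacent isopropenyl group and the 4-silyloxy group (both on one face), which puts vinyl trans to isopropenyl and gives the 1S carbinol.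

Step 5
Reactants: 6 (1S,4S,6S)-4-silyloxy-1-ethenyl-3-methyl-6-isopropenylcyclohex-2-en-1-ol
Product: 9 (2Z,4S,6E)-4-[(tert-butyldimethylsilyl)oxy]-3,7-dimethylcyclodeca-2,6-dien-1-one, via potassium alkoxide of the carbinol 7 (not isolated), via potassium enolate of the dienone 8 (not isolated)
Conditions: KH, 18-crown-6, THF, 0 °C to rt; AcOH, −78 °C
Reagents that add atoms: none
Why: KH with 18-crown-6 gives the dissociated alkoxide 7, whose oxyanion weakens the adjacent ring bond between the carbinol carbon and the isopropenyl-bearing carbon, so the 1,5-diene made of the vinyl group, these two ring carbons and the isopropenyl group undergoes a concerted [3,3] sigmatropic shift near room temperature (anionic oxy-Cope rearrangement). The closest known reaction type is the anionic oxy-Cope ring expansion of 1,2-dialkenylcyclohexanols to cyclodec-5-enones. The ten-membered ring is not closed end to end: the C8–C9 bond forms between the two alkene termini inside a six-membered chair transition state while the six-membered ring bond breaks, a four-atom ring expansion without macrocyclisation entropy. No stereocentre is created; the silyloxy-bearing carbon (future C3, S) is untouched and the two ring stereocentres at the breaking bond become sp2. The E geometry of C1=C10 should follow from the chair in which both ring bonds are equatorial, which is available because vinyl and isopropenyl are trans-diequatorial in 6, and the Z geometry of C4=C5 is inherited from the cyclohexene ring. Participation of the ring alkene in place of the vinyl group would need a bridged boat-like transition state and is not expected. Formation of the enolate 8 makes the step irreversible and defines the enolate as C6(O)=C7; protonation with acetic acid at −78 °C should give 9 before the enolate can equilibrate, and the silyl ether is inert to KH.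

Step 6
Reactants: 10 ethyl 2-(hydroxymethyl)prop-2-enoate
Product: 11 ethyl 2-{[(triisopropylsilyl)oxy]methyl}prop-2-enoate
Conditions: TIPSCl, imidazole, CH2Cl2, rt
Reagents that add atoms: triisopropylsilyl chloride, CC(C)[Si](Cl)(C(C)C)C(C)C
Why: Standard silylation of a primary alcohol; the bulky triisopropylsilyl group is chosen because it resists oxygen-to-oxygen migration in the later aldolate and shields the C13 hydrogens in step 10.

Step 7
Reactants: 11 ethyl 2-{[(triisopropylsilyl)oxy]methyl}prop-2-enoate
Product: 13 ethyl 2-oxo-3-[(triisopropylsilyl)oxy]propanoate, via ozonide 12 (not isolated)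
Conditions: O3, CH2Cl2, −78 °C; then Me2S, −78 °C to rt
Reagents that add atoms: ozone, [O-][O+]=O
Why: Ozonolysis of the 1,1-disubstituted acrylate alkene with reductive work-up gives the α-keto ester and formaldehyde; 13 is used directly because α-keto esters hydrate readily.

Step 8
Reactants: 9 (2Z,4S,6E)-4-silyloxy-3,7-dimethylcyclodeca-2,6-dien-1-one; 13 ethyl 2-oxo-3-[(triisopropylsilyl)oxy]propanoate
Product: 15 ethyl 2-[(3Z,5S,7E)-5-[(tert-butyldimethylsilyl)oxy]-4,8-dimethyl-2-oxocyclodeca-3,7-dien-1-yl]-2-hydroxy-3-[(triisopropylsilyl)oxy]propanoate, via lithium enolate of the dienone 14 (not isolated)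
Conditions: LiN(iPr)2, THF, −78 °C; then 13, −78 °C; AcOH, −78 °C
Reagents that add atoms: none
Why: Kinetic deprotonation of the enone at the α′ carbon C7 (not at a γ position) and aldol addition of lithium enolate 14 to the highly electrophilic keto carbonyl of 13; the cold quench is meant to prevent retro-aldol cleavage and silyl migration. The two new centres (C7, C11) need no control because both become sp2 in step 10.

Step 9
Reactants: 15 aldol adduct (C6 ketone, C11 tertiary alcohol, ethyl ester)
Product: 17 (3S,6R)-3-[(tert-butyldimethylsilyl)oxy]-11-hydroxy-13-[(triisopropylsilyl)oxy]germacra-1(10)E,4Z-dien-12,6-olide, via diol ester 16 (not isolated)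
Conditions: NaBH4, CeCl3·7H2O, MeOH, −78 °C; work-up; then K2CO3 (0.2 equiv), MeOH, 0 °C
Reagents that add atoms: none
Why: Luche 1,2-reduction of the enone carbonyl, then base-catalysed lactonisation of the γ-hydroxy ester 16 (5-exo-trig acyl substitution, ethanol lost). Hydride is expected to arrive from the ring periphery; with C3–H eclipsing the Z alkene this should give the 3,6-trans alcohol (6R). This facial preference is an expectation and is treated as a risk below.

Step 10
Reactants: 17 11-hydroxy lactone
Product: 19 (3S,6R)-3-[(tert-butyldimethylsilyl)oxy]-13-[(triisopropylsilyl)oxy]germacra-1(10)E,4Z,7(11)-trien-12,6-olide, via chlorosulfite of the tertiary alcohol 18 (not isolated)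
Conditions: SOCl2, pyridine, CH2Cl2, −20 to 0 °C
Reagents that add atoms: none
Why: Dehydration of the tertiary α-hydroxy lactone through chlorosulfite 18 by pyridine-promoted E2 elimination. Loss of the C7 hydrogen gives the conjugated tetrasubstituted butenolide alkene, whereas the C13 hydrogens are shielded by the triisopropylsilyl group and would lead to a less substituted enol ether. Both undefined centres disappear and C6 is not touched.

Step 11
Reactants: 19 bis-silyl butenolide
Product: 20 (3S,6R)-3,13-dihydroxygermacra-1(10)E,4Z,7(11)-trien-12,6-olide
Conditions: Bu4NF, AcOH, THF, 0 °C to rt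
Reagents that add atoms: none
Why: Fluoride cleavage of both silyl ethers, driven by Si–F bond formation; the acetic acid buffer keeps the medium from deprotonating C6–H of the butenolide and from promoting oxa-Michael addition of the C3 hydroxyl.

Step 12
Reactants: 20 3,13-diol
Product: 21 (3S,6R)-3,13-diacetoxygermacra-1(10)E,4Z,7(11)-trien-12,6-olide
Conditions: Ac2O, pyridine, DMAP (cat.), CH2Cl2, 0 °C to rt
Reagents that add atoms: acetic anhydride, CC(=O)OC(C)=O
Why: Nucleophile-catalysed acylation of one primary and one secondary allylic alcohol; no other hydroxyl is present, so no differentiation is needed.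

Step 13
Reactants: 21 3,13-diacetate
Product: 23 (1R,3S,6R)-3,13-diacetoxy-1-hydroxygermacra-4Z,7(11),10(14)-trien-12,6-olide, via C1 hydroperoxide 22 (not isolated)
Conditions: O2, hν (visible), tetraphenylporphyrin (cat.), CH2Cl2, −20 °C; then PPh3, 0 °C
Reagents that add atoms: dioxygen, O=O
Why: Schenck ene reaction of singlet oxygen with the only electron-rich alkene, C1=C10 (C4=C5 is deactivated by two allylic oxygens and C7=C11 is an acceptor alkene). Oxygen bonds to C1, hydrogen is taken from the C14 methyl on the more substituted side of the alkene, the double bond moves to C10=C14, and PPh3 reduces hydroperoxide 22 to the alcohol. Attack on the exposed outer face of the in-ring E alkene is expected to give 1R.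

## Compound list

1 | (S)-(+)-carvone, (5S)-2-methyl-5-(prop-1-en-2-yl)cyclohex-2-en-1-one | CC1=CC[C@@H](CC1=O)C(C)=C | starting material
2 | (1S,5S)-2-methyl-5-(prop-1-en-2-yl)cyclohex-2-en-1-ol (cis-carveol) | CC1=CC[C@@H](C[C@@H]1O)C(C)=C | intermediate
3 | tert-butyl(dimethyl){[(1S,5S)-2-methyl-5-(prop-1-en-2-yl)cyclohex-2-en-1-yl]oxy}silane | CC1=CC[C@@H](C[C@@H]1O[Si](C)(C)C(C)(C)C)C(C)=C | intermediate
4 | (4S,6S)-4-[(tert-butyldimethylsilyl)oxy]-3-methyl-6-(prop-1-en-2-yl)cyclohex-2-en-1-one | CC1=CC(=O)[C@@H](C[C@@H]1O[Si](C)(C)C(C)(C)C)C(C)=C | intermediate
5 | vinylmagnesium bromide | C=C[Mg]Br | starting material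
6 | (1S,4S,6S)-4-[(tert-butyldimethylsilyl)oxy]-1-ethenyl-3-methyl-6-(prop-1-en-2-yl)cyclohex-2-en-1-ol | C=C[C@]1(O)C=C(C)[C@@H](O[Si](C)(C)C(C)(C)C)C[C@H]1C(C)=C | intermediate
7 | potassium alkoxide of 6 | C=C[C@]1([O-])C=C(C)[C@@H](O[Si](C)(C)C(C)(C)C)C[C@H]1C(C)=C.[K+] | intermediate
8 | potassium enolate of 9 (C6–O, C6=C7, ring-E) | C/C1=C\C[C@H](O[Si](C)(C)C(C)(C)C)/C(C)=C\C([O-])=C\CC1.[K+] | intermediate
9 | (2Z,4S,6E)-4-[(tert-butyldimethylsilyl)oxy]-3,7-dimethylcyclodeca-2,6-dien-1-one | C/C1=C\C[C@H](O[Si](C)(C)C(C)(C)C)/C(C)=C\C(=O)CCC1 | intermediate
10 | ethyl 2-(hydroxymethyl)prop-2-enoate | C=C(CO)C(=O)OCC | starting material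
11 | ethyl 2-{[(triisopropylsilyl)oxy]methyl}prop-2-enoate | C=C(CO[Si](C(C)C)(C(C)C)C(C)C)C(=O)OCC | intermediate
12 | ethyl 3-{[(triisopropylsilyl)oxy]methyl}-1,2,4-trioxolane-3-carboxylate | CCOC(=O)C1(CO[Si](C(C)C)(C(C)C)C(C)C)OCOO1 | intermediate
13 | ethyl 2-oxo-3-[(triisopropylsilyl)oxy]propanoate | CCOC(=O)C(=O)CO[Si](C(C)C)(C(C)C)C(C)C | intermediate
14 | lithium enolate of 9 (C6–O, C6=C7, geometry not defined) | C/C1=C\C[C@H](O[Si](C)(C)C(C)(C)C)/C(C)=C\C([O-])=CCC1.[Li+] | intermediate
15 | ethyl 2-[(3Z,5S,7E)-5-[(tert-butyldimethylsilyl)oxy]-4,8-dimethyl-2-oxocyclodeca-3,7-dien-1-yl]-2-hydroxy-3-[(triisopropylsilyl)oxy]propanoate (mixture at C7, C11) | CCOC(=O)C(O)(CO[Si](C(C)C)(C(C)C)C(C)C)C1CC/C(C)=C/C[C@H](O[Si](C)(C)C(C)(C)C)/C(C)=C\C1=O | intermediate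
16 | 6R alcohol of 15: ethyl 2-[(2R,3Z,5S,7E)-5-[(tert-butyldimethylsilyl)oxy]-2-hydroxy-4,8-dimethylcyclodeca-3,7-dien-1-yl]-2-hydroxy-3-[(triisopropylsilyl)oxy]propanoate | CCOC(=O)C(O)(CO[Si](C(C)C)(C(C)C)C(C)C)C1CC/C(C)=C/C[C@H](O[Si](C)(C)C(C)(C)C)/C(C)=C\[C@H]1O | intermediate
17 | (3S,6R)-3-[(tert-butyldimethylsilyl)oxy]-11-hydroxy-13-[(triisopropylsilyl)oxy]germacra-1(10)E,4Z-dien-12,6-olide (mixture at C7, C11) | C/C1=C\C[C@H](O[Si](C)(C)C(C)(C)C)/C(C)=C\[C@H]2OC(=O)C(O)(CO[Si](C(C)C)(C(C)C)C(C)C)C2CC1 | intermediate
18 | C11 chlorosulfite of 17 | C/C1=C\C[C@H](O[Si](C)(C)C(C)(C)C)/C(C)=C\[C@H]2OC(=O)C(OS(=O)Cl)(CO[Si](C(C)C)(C(C)C)C(C)C)C2CC1 | intermediate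
19 | (3S,6R)-3-[(tert-butyldimethylsilyl)oxy]-13-[(triisopropylsilyl)oxy]germacra-1(10)E,4Z,7(11)-trien-12,6-olide | C/C1=C\C[C@H](O[Si](C)(C)C(C)(C)C)/C(C)=C\[C@H]2OC(=O)C(CO[Si](C(C)C)(C(C)C)C(C)C)=C2CC1 | intermediate
20 | (3S,6R)-3,13-dihydroxygermacra-1(10)E,4Z,7(11)-trien-12,6-olide | C/C1=C\C[C@H](O)/C(C)=C\[C@H]2OC(=O)C(CO)=C2CC1 | intermediate
21 | (3S,6R)-3,13-diacetoxygermacra-1(10)E,4Z,7(11)-trien-12,6-olide | C/C1=C\C[C@H](OC(C)=O)/C(C)=C\[C@H]2OC(=O)C(COC(C)=O)=C2CC1 | intermediate
22 | (1R,3S,6R)-3,13-diacetoxy-1-hydroperoxygermacra-4Z,7(11),10(14)-trien-12,6-olide | C=C1CCC2=C(COC(C)=O)C(=O)O[C@@H]2/C=C(/C)[C@@H](OC(C)=O)C[C@H]1OO | intermediate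
23 | (1R,3S,6R)-3,13-diacetoxy-1-hydroxygermacra-4Z,7(11),10(14)-trien-12,6-olide (CNP0227830.1) | C=C1CCC2=C(COC(C)=O)C(=O)O[C@@H]2/C=C(/C)[C@@H](OC(C)=O)C[C@H]1O | target

## Step count and least certain steps

Total step count: 13. Longest linear sequence: 11 (steps 1–5 and 8–13); steps 6–7 make the side reagent 13.

Step 5 (key step). What may go wrong: the strongly basic enolate 8 may equilibrate toward the extended dienolate before the quench, with loss of the Z geometry or β-elimination of the silyloxy group, and heterolytic cleavage of alkoxide 7 may compete with the concerted shift. Fallback, from 6 back to 9: silylation of the tertiary alcohol (Me3SiCl, imidazole) gives the trimethylsilyl ether F1. Neutral thermal siloxy-Cope rearrangement (degassed o-dichlorobenzene, about 200 °C) through the same chair gives the trimethylsilyl enol ether F2. Methanolysis (K2CO3, MeOH, 0 °C) of the enol ether returns 9 without a free enolate at elevated temperature.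

Step 3. What may go wrong: insufficient site selectivity of the C–H oxidation (attack at the silyloxy methine or at the allylic methyl groups), or isomerisation of the α-isopropenyl ketone into conjugation. Fallback, from 2 back to 4: hydroxyl-directed epoxidation (VO(acac)2, t-BuOOH) gives the syn epoxy alcohol F3, and silylation gives its tert-butyldimethylsilyl ether F4. Opening with PhSeNa (from PhSeSePh and NaBH4) at the less substituted epoxide carbon gives the hydroxy selenide F5. Oxidation with H2O2 brings about syn elimination away from the hydroxyl to the tertiary allylic alcohol F6. Oxidative 1,3-transposition (pyridinium chlorochromate, NaOAc, CH2Cl2; Babler–Dauben oxidation) then gives 4.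

Step 9. What may go wrong: poor or reversed facial selectivity of hydride delivery at C6, because the substrate is a diastereomer mixture at C7 and C11 and the conformation of the medium ring is not known; retro-aldol cleavage before reduction is a lesser concern. Fallback, from 15 back to 17: the reduction is run as in step 9 but the carbonate treatment is omitted. If this delivers mainly the 6S diol ester F7, a Mitsunobu reaction (PPh3, DIAD, 4-nitrobenzoic acid) inverts the secondary allylic alcohol, the tertiary one being unreactive, to the 6R 4-nitrobenzoate F8. K2CO3 in MeOH removes the aryl ester and the freed alkoxide closes the lactone to 17.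

Step 10. What may go wrong: elimination in the wrong direction (toward C13, forming a silyl enol ether) for those diastereomers of 17 that have no C7 hydrogen anti to the leaving group. Fallback, from 15 back to 19: dehydration is done before reduction. (CF3CO)2O and Et3N, then DBU, effect an E1cB elimination through the C6 ketone enolate, which can involve only C7–H, and give the γ-oxo enoate F9. Its geometric isomers can equilibrate through the dienolate, and the one with the ester cis to C6 is needed. Luche reduction of F9 gives the C6 alcohol, which lactonises onto the cis ester to 19.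

Step 13. What may go wrong: poor facial selectivity at C1, or hydrogen abstraction from C2 or C9 in place of C14. Fallback, from 21 back to 23: if photooxygenation and reduction as in step 13 give mainly the 1S alcohol F10, oxidation (Dess–Martin periodinane) gives the α-methylene ketone F11. Reagent-controlled reduction ((S)-Me-CBS oxazaborolidine, catecholborane, toluene, −78 °C) should deliver the 1R alcohol 23 if the 1,1-disubstituted alkenyl group acts as the large substituent.

## Further compounds

F1 | step 5 | trimethylsilyl ether of 6 | C=C[C@]1(O[Si](C)(C)C)C=C(C)[C@@H](O[Si](C)(C)C(C)(C)C)C[C@H]1C(C)=C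
F2 | step 5 | trimethylsilyl enol ether of 9 (C6–O, C6=C7, ring-E) | C/C1=C\C[C@H](O[Si](C)(C)C(C)(C)C)/C(C)=C\C(O[Si](C)(C)C)=C\CC1
F3 | step 3 | syn-2,3-epoxide of cis-carveol (oxirane oxygen cis to the hydroxyl) | C[C@@]12O[C@@H]1C[C@@H](C[C@@H]2O)C(C)=C
F4 | step 3 | tert-butyldimethylsilyl ether of F3 | C[C@@]12O[C@@H]1C[C@@H](C[C@@H]2O[Si](C)(C)C(C)(C)C)C(C)=C
F5 | step 3 | hydroxy selenide (tertiary alcohol at the methyl-bearing carbon, phenylselanyl trans to it on the next carbon) | C[C@@]1(O)[C@@H]([Se]c2ccccc2)C[C@@H](C[C@@H]1O[Si](C)(C)C(C)(C)C)C(C)=C
F6 | step 3 | tertiary allylic alcohol, 2-silyloxy-1-methyl-4-isopropenylcyclohex-5-en-1-ol | C[C@@]1(O)C=C[C@@H](C[C@@H]1O[Si](C)(C)C(C)(C)C)C(C)=C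
F7 | step 9 | 6S epimer of diol ester 16 | CCOC(=O)C(O)(CO[Si](C(C)C)(C(C)C)C(C)C)C1CC/C(C)=C/C[C@H](O[Si](C)(C)C(C)(C)C)/C(C)=C\[C@@H]1O
F8 | step 9 | 6R 4-nitrobenzoate of the diol ester | CCOC(=O)C(O)(CO[Si](C(C)C)(C(C)C)C(C)C)C1CC/C(C)=C/C[C@H](O[Si](C)(C)C(C)(C)C)/C(C)=C\[C@H]1OC(=O)c1ccc(cc1)[N+](=O)[O-]
F9 | step 10 | γ-oxo enoate, C7=C11 alkene with the ester cis to C6 | CCOC(=O)/C(CO[Si](C(C)C)(C(C)C)C(C)C)=C1/CC/C(C)=C/C[C@H](O[Si](C)(C)C(C)(C)C)/C(C)=C\C1=O
F10 | step 13 | 1S epimer of 23 | C=C1CCC2=C(COC(C)=O)C(=O)O[C@@H]2/C=C(/C)[C@@H](OC(C)=O)C[C@@H]1O
F11 | step 13 | 1-oxo compound, (3S,6R)-3,13-diacetoxy-1-oxogermacra-4Z,7(11),10(14)-trien-12,6-olide | C=C1CCC2=C(COC(C)=O)C(=O)O[C@@H]2/C=C(/C)[C@@H](OC(C)=O)CC1=O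
A1 | alternative 1 | isoxazoline-bridged germacranolide (N–O bridge from C1 to C3) | C=C1CCC2=C(COC(C)=O)C(=O)O[C@@H]2/C=C(/C)[C@@H]3CC1=NO3
A2 | alternative 1 | open-chain C1 aldoxime with Z-diene and butenolide | C=C(C=NO)CCC1=C(COC(C)=O)C(=O)O[C@@H]1/C=C(/C)C=C
A3 | alternative 1 | nitrile oxide from A2 | C=C(C#[N+][O-])CCC1=C(COC(C)=O)C(=O)O[C@@H]1/C=C(/C)C=C
A4 | alternative 2 | bicyclic germacranolide with C3 4-methoxybenzyl ether and silyl ethers at C1 and C13 | C=C1CCC2=C(CO[Si](C)(C)C(C)(C)C)C(=O)O[C@@H]2/C=C(/C)[C@@H](OCc2ccc(OC)cc2)C[C@H]1O[Si](C)(C)C(C)(C)C
A5 | alternative 2 | seco Z-alkenyl iodide with γ-unsubstituted butenolide | C=C(CCC1=C(CO[Si](C)(C)C(C)(C)C)C(=O)OC1)[C@H](O[Si](C)(C)C(C)(C)C)C[C@H](OCc1ccc(OC)cc1)/C(C)=C\I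
A6 | alternative 3 | bicyclic germacranolide with C3 acetate and silyl ethers at C1 and C13 | C=C1CCC2=C(CO[Si](C)(C)C(C)(C)C)C(=O)O[C@@H]2/C=C(/C)[C@@H](OC(C)=O)C[C@H]1O[Si](C)(C)C(C)(C)C
A7 | alternative 3 | seco iodo enoate Z-enal | O=C/C=C(/C)[C@@H](OC(C)=O)C[C@@H](O[Si](C)(C)C(C)(C)C)C(=C)CC/C(I)=C(\CO[Si](C)(C)C(C)(C)C)C(=O)OC
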